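**Retrosynthetic overview** (ring atoms numbered as in the target, C1 = C=O, C6 bears the chain; chain atoms primed from C1')
1. Target ⇐ one acidic unmasking (C1 dimethyl ketal → enone, O5/O6 acetonide, O4 silyl ether) of a protected cyclohexene that already carries the complete (12'Z)-henicosenyl chain.
2. Chain ⇐ C11'–C12' disconnection: Zweifel olefination of the primary alkyl pinacol boronic ester ring–(CH2)11–Bpin with (E)-dec-1-enyllithium. Boron is a temporary tether holding C11' and C12' on one atom; the 1,2-shift makes the bond and the anti elimination fixes the Z geometry. The union is late because the chain alkene would not survive the ring osmylation.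
3. Enabling feature: the Z-C12'=C13' alkene has on its ring side an unbranched primary carbon (C11') at the end of an eleven-methylene spacer. C11' can therefore carry boron and migrate, while the six-membered ring (C1 as ketal, O4/O5/O6 capped) stays out of reach of the organolithium and of iodine.
4. Ring stereotriad ⇐ the benzene ring of 3-bromo-4-methoxyphenol, dearomatised with PhI(OAc)2/MeOH to a quinone monoketal. A temporary bromine at C3 lets a CBS reduction set C4 and shields C2=C3; osmylation anti to O4 then sets C5/C6.
5. Ring order: the carbocycle is never closed (it comes from the arene); then the dioxolane (acetonide, temporary), then the dioxaborolane (temporary, expelled in the key step).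

Key step: step 11

Assumption: brief aqueous TFA is taken to leave the free 4,5,6-trihydroxy enone intact, as it does for closely related trihydroxycyclohexenones; the three starting materials are treated as catalogue compounds.

**Route**

Step 1
Reactants: 1 11-chloroundec-1-ene; 2 3-bromo-4-methoxyphenol
Product: 4 3-(11-chloroundecyl)-4-methoxyphenol, via B-(11-chloroundecyl)-9-borabicyclo[3.3.1]nonane 3 (not isolated)
Conditions: 9-BBN, THF, 0 °C → rt; then 2, Pd(dppf)Cl2 (3 mol %), K3PO4 (aq), THF/H2O, 60 °C
Reagents that add atoms: none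
Why: anti-Markovnikov hydroboration of the terminal alkene followed by B-alkyl Suzuki–Miyaura coupling should join C1' to the arene carbon ortho to OMe, because the primary C–Cl bond is inert to zerovalent palladium and, in aqueous THF without a dipolar cosolvent, to the phenoxide; no stereocenter is formed.

Step 2
Reactants: 4 3-(11-chloroundecyl)-4-methoxyphenol
Product: 5 2-bromo-5-(11-chloroundecyl)-4-methoxyphenol
Conditions: NBS (1.0 equiv), MeCN, −20 → 0 °C
Reagents that add atoms: N-bromosuccinimide, O=C1CCC(=O)N1Br
Why: electrophilic aromatic bromination is directed ortho to the free phenol (para is blocked by OMe), and of the two ortho positions the one para to the chain is open while the other is flanked by OH and the chain; no stereocenter is formed.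

Step 3
Reactants: 5 2-bromo-5-(11-chloroundecyl)-4-methoxyphenol
Product: 6 2-bromo-5-(11-chloroundecyl)-4,4-dimethoxycyclohexa-2,5-dien-1-one
Conditions: PhI(OAc)2 (1.1 equiv), MeOH, 0 °C; NaHCO3 work-up
Reagents that add atoms: methanol, CO
Why: oxidative dearomatisation of a p-methoxyphenol by the trivalent iodine reagent in methanol (quinone monoketal formation) places the second methoxy group on the para carbon, so the pattern of 5 fixes the regiochemistry (C=O at the former phenol carbon, Br α to it, chain next to the ketal); no stereocenter is formed.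

Step 4
Reactants: 6 2-bromo-5-(11-chloroundecyl)-4,4-dimethoxycyclohexa-2,5-dien-1-one
Product: 7 (1R)-2-bromo-5-(11-chloroundecyl)-4,4-dimethoxycyclohexa-2,5-dien-1-ol
Conditions: (S)-2-methyl-CBS-oxazaborolidine (20 mol %), BH3·SMe2, THF, −30 °C; MeOH quench, NaHCO3 (aq)
Reagents that add atoms: none
Why: Corey–Bakshi–Shibata 1,2-reduction, for which α-bromo enones are among the best substrates: the C–Br flank acts as the large group and the unsubstituted vinylic CH flank as the small one, so the (S)-catalyst should deliver hydride to the face that gives the (1R)-alcohol (the future C4), and acid is avoided in the work-up because the dienol ketal aromatises easily.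

Step 5
Reactants: 7 (1R)-2-bromo-5-(11-chloroundecyl)-4,4-dimethoxycyclohexa-2,5-dien-1-ol
Product: 8 (1R)-2-bromo-1-(tert-butyldimethylsilyloxy)-5-(11-chloroundecyl)-4,4-dimethoxycyclohexa-2,5-diene
Conditions: TBSCl, imidazole, DMF, 0 °C → rt
Reagents that add atoms: tert-butyldimethylsilyl chloride, C[Si](C)(Cl)C(C)(C)C
Why: standard silylation of a secondary alcohol caps the aromatisation-prone bis-allylic carbinol and installs the bulky allylic group that steers the next step; the configuration is untouched.

Step 6
Reactants: 8 (1R)-2-bromo-1-(tert-butyldimethylsilyloxy)-5-(11-chloroundecyl)-4,4-dimethoxycyclohexa-2,5-diene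
Product: 9 (1R,2R,3R)-4-bromo-3-(tert-butyldimethylsilyloxy)-1-(11-chloroundecyl)-6,6-dimethoxycyclohex-4-ene-1,2-diol
Conditions: OsO4 (5 mol %), NMO, acetone/H2O, rt
Reagents that add atoms: osmium tetroxide (transfers both oxygens, regenerated), O=[Os](=O)(=O)=O; N-methylmorpholine N-oxide, C[N+]1([O-])CCOCC1; water, O
Why: catalytic syn-dihydroxylation should occur only at the electron-richer trisubstituted alkene (the bromoalkene is deactivated) and on the face anti to the allylic silyloxy group, the usual sense for osmylation of cyclic allylic ethers, the ketal carbon carrying a methoxy group on either face; this sets C6 and C5 of the target cis to each other and trans to O4.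

Step 7
Reactants: 9 (1R,2R,3R)-4-bromo-3-(tert-butyldimethylsilyloxy)-1-(11-chloroundecyl)-6,6-dimethoxycyclohex-4-ene-1,2-diol
Product: 10 (1R,2R,3R)-4-bromo-3-(tert-butyldimethylsilyloxy)-1-(11-chloroundecyl)-6,6-dimethoxycyclohex-4-ene-1,2-diol 1,2-acetonide
Conditions: 2,2-dimethoxypropane, pyridinium p-toluenesulfonate (cat.), CH2Cl2, rt
Reagents that add atoms: 2,2-dimethoxypropane, COC(C)(C)OC
Why: acid-catalysed transacetalisation closes the dioxolane on the cis-1,2-diol while the water-free medium keeps the ring dimethyl ketal in place; no stereocenter changes.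

Step 8
Reactants: 10 (1R,2R,3R)-4-bromo-3-(tert-butyldimethylsilyloxy)-1-(11-chloroundecyl)-6,6-dimethoxycyclohex-4-ene-1,2-diol 1,2-acetonide
Product: 11 (1R,2R,3S)-3-(tert-butyldimethylsilyloxy)-1-(11-chloroundecyl)-6,6-dimethoxycyclohex-4-ene-1,2-diol 1,2-acetonide
Conditions: Pd(OAc)2 (5 mol %), PPh3 (10 mol %), HCO2H, Et3N, DMF, 60 °C
Reagents that add atoms: none
Why: palladium-catalysed formate hydrogenolysis of the alkenyl bromide (oxidative addition to zerovalent palladium, decarboxylation of formate to a hydride, reductive elimination) removes the auxiliary bromine once it has done its work, the primary chloride, ketals and silyl ether being inert; it precedes the copper step, where a C(sp2)–Br bond would compete (the descriptor at C3 changes only because the priorities change).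

Step 9
Reactants: 11 (1R,2R,3S)-3-(tert-butyldimethylsilyloxy)-1-(11-chloroundecyl)-6,6-dimethoxycyclohex-4-ene-1,2-diol 1,2-acetonide
Product: 12 (1R,2R,3S)-3-(tert-butyldimethylsilyloxy)-6,6-dimethoxy-1-[11-(4,4,5,5-tetramethyl-1,3,2-dioxaborolan-2-yl)undecyl]cyclohex-4-ene-1,2-diol 1,2-acetonide
Conditions: B2pin2, CuCl (10 mol %), Xantphos (10 mol %), KOtBu, THF, rt
Reagents that add atoms: bis(pinacolato)diboron, CC1(C)OB(OC1(C)C)B1OC(C)(C)C(C)(C)O1
Why: copper-catalysed boryl substitution of an unactivated primary alkyl chloride by the alkoxide-activated monovalent copper boryl species, a reaction type that tolerates ethers, acetals and isolated alkenes; no stereocenter is involved.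

Step 10
Reactants: 13 dec-1-yne
Product: 15 (E)-1-iododec-1-ene, via (E)-dec-1-enylzirconocene chloride 14 (not isolated)
Conditions: Cp2Zr(H)Cl, THF, rt; then I2, 0 °C
Reagents that add atoms: iodine, II
Why: syn hydrozirconation of the terminal alkyne places zirconium on C1 trans to the octyl chain and iodinolysis of the C–Zr bond proceeds with retention, so the E iodide should result.

Step 11
Reactants: 12 (1R,2R,3S)-3-(tert-butyldimethylsilyloxy)-6,6-dimethoxy-1-[11-(4,4,5,5-tetramethyl-1,3,2-dioxaborolan-2-yl)undecyl]cyclohex-4-ene-1,2-diol 1,2-acetonide; 15 (E)-1-iododec-1-ene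
Product: 19 (1R,2R,3S)-3-(tert-butyldimethylsilyloxy)-1-[(12Z)-henicos-12-en-1-yl]-6,6-dimethoxycyclohex-4-ene-1,2-diol 1,2-acetonide, via (E)-dec-1-enyllithium 16 (not isolated), via lithium alkenyl(alkyl)pinacolatoborate 17 (not isolated), via β-iodoalkyl boronic ester 18 (not isolated)
Conditions: 15 (1.4 equiv), t-BuLi (2 equiv per 15), Et2O, −78 °C; 12, THF, −78 °C; I2, MeOH/THF, −78 °C; NaOMe, MeOH, −78 °C → rt; Na2S2O3 (aq)
Reagents that add atoms: none
Why: Zweifel olefination: I/Li exchange gives 16 with retention, which adds to the trivalent boron of 12 to form the tetracoordinate borate 17, so that C11' and C12' sit on the same boron atom; iodine then activates the alkenyl π bond as an iodonium ion, the primary C11' group migrates from boron to C12' anti to the new C13'–I bond (18), and methoxide adds to boron so that B and I leave by anti elimination. The closest known reaction type is exactly this iodine/methoxide olefination of pinacol boronic esters with alkenyllithium reagents, here applied to a primary alkyl boronic ester carrying a protected polyol. No ring is closed: the dioxaborolane serves only as a temporary tether and is expelled as its methyl borate. The only new stereo element is the C12'=C13' geometry, controlled by the mechanism alone: anti migration followed by anti elimination inverts the E geometry of 16 to the Z alkene stereospecifically, while C4, C5 and C6 lie eleven atoms away and are not involved. The step needs (i) migration of C11' only, secured because the pinacol oxygens do not migrate and C11' is the sole sp3 carbon on boron, and (ii) chemoselectivity of the organolithium and of iodine, secured because the ring has no carbonyl or OH (C1 is a dimethyl ketal, O4 a silyl ether, O5/O6 an acetonide) and its only alkene lies between two oxygenated sp3 carbons, far less nucleophilic than the alkenyl borate that consumes the iodine at −78 °C.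

Step 12
Reactants: 19 (1R,2R,3S)-3-(tert-butyldimethylsilyloxy)-1-[(12Z)-henicos-12-en-1-yl]-6,6-dimethoxycyclohex-4-ene-1,2-diol 1,2-acetonide
Product: 20 (4S,5R,6R)-4,5,6-trihydroxy-6-[(12Z)-henicos-12-en-1-yl]cyclohex-2-en-1-one
Conditions: TFA/H2O (9:1), 0 °C → rt
Reagents that add atoms: water, O
Why: aqueous acid should hydrolyse the allylic dimethyl ketal to the C1 enone and cleave the acetonide and the secondary silyl ether in the same operation (acetal hydrolysis and acidic desilylation) without touching a stereocenter, and because C6 is fully substituted the α-hydroxy ketone can neither epimerise nor dehydrate through enolisation, the isolated Z alkene being inert.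

**Compound list**
1 | 11-chloroundec-1-ene | C=CCCCCCCCCCCl | starting material
2 | 3-bromo-4-methoxyphenol | COc1ccc(O)cc1Br | starting material
3 | B-(11-chloroundecyl)-9-borabicyclo[3.3.1]nonane | ClCCCCCCCCCCCB1C2CCCC1CCC2 | intermediate (not isolated)
4 | 3-(11-chloroundecyl)-4-methoxyphenol | COc1ccc(O)cc1CCCCCCCCCCCCl | intermediate
5 | 2-bromo-5-(11-chloroundecyl)-4-methoxyphenol | COc1cc(Br)c(O)cc1CCCCCCCCCCCCl | intermediate
6 | 2-bromo-5-(11-chloroundecyl)-4,4-dimethoxycyclohexa-2,5-dien-1-one | O=C1C(Br)=CC(OC)(OC)C(CCCCCCCCCCCCl)=C1 | intermediate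
7 | (1R)-2-bromo-5-(11-chloroundecyl)-4,4-dimethoxycyclohexa-2,5-dien-1-ol | ClCCCCCCCCCCCC1=C[C@@H](O)C(Br)=CC1(OC)OC | intermediate
8 | (1R)-2-bromo-1-(tert-butyldimethylsilyloxy)-5-(11-chloroundecyl)-4,4-dimethoxycyclohexa-2,5-diene | ClCCCCCCCCCCCC1=C[C@@H](O[Si](C)(C)C(C)(C)C)C(Br)=CC1(OC)OC | intermediate
9 | (1R,2R,3R)-4-bromo-3-(tert-butyldimethylsilyloxy)-1-(11-chloroundecyl)-6,6-dimethoxycyclohex-4-ene-1,2-diol | ClCCCCCCCCCCC[C@]1(O)C(OC)(OC)C=C(Br)[C@H](O[Si](C)(C)C(C)(C)C)[C@H]1O | intermediate
10 | 1,2-acetonide of 9 | ClCCCCCCCCCCC[C@]1(OC(C)(C)O2)C(OC)(OC)C=C(Br)[C@H](O[Si](C)(C)C(C)(C)C)[C@H]12 | intermediate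
11 | (1R,2R,3S)-3-(tert-butyldimethylsilyloxy)-1-(11-chloroundecyl)-6,6-dimethoxycyclohex-4-ene-1,2-diol 1,2-acetonide | ClCCCCCCCCCCC[C@]1(OC(C)(C)O2)C(OC)(OC)C=C[C@H](O[Si](C)(C)C(C)(C)C)[C@H]12 | intermediate
12 | pinacol boronic ester (Cl of 11 replaced by Bpin) | CC1(C)OB(CCCCCCCCCCC[C@]2(OC(C)(C)O3)C(OC)(OC)C=C[C@H](O[Si](C)(C)C(C)(C)C)[C@H]23)OC1(C)C | intermediate
13 | dec-1-yne | C#CCCCCCCCC | starting material
14 | (E)-dec-1-enylzirconocene chloride | CCCCCCCC/C=C/[Zr](Cl)(C1C=CC=C1)C1C=CC=C1 | intermediate (not isolated)
15 | (E)-1-iododec-1-ene | CCCCCCCC/C=C/I | intermediate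
16 | (E)-dec-1-enyllithium | CCCCCCCC/C=C/[Li] | intermediate (not isolated)
17 | lithium (E)-dec-1-enyl(alkyl)pinacolatoborate from 12 and 16 | [Li+].CCCCCCCC/C=C/[B-]1(CCCCCCCCCCC[C@]2(OC(C)(C)O3)C(OC)(OC)C=C[C@H](O[Si](C)(C)C(C)(C)C)[C@H]23)OC(C)(C)C(C)(C)O1 | intermediate (not isolated)
18 | β-iodoalkyl boronic ester (anti adduct; one of the two diastereomers at C12'/C13' shown, both give the same alkene) | CCCCCCCC[C@H](I)[C@@H](B1OC(C)(C)C(C)(C)O1)CCCCCCCCCCC[C@]2(OC(C)(C)O3)C(OC)(OC)C=C[C@H](O[Si](C)(C)C(C)(C)C)[C@H]23 | intermediate (not isolated)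
19 | (1R,2R,3S)-3-(tert-butyldimethylsilyloxy)-1-[(12Z)-henicos-12-en-1-yl]-6,6-dimethoxycyclohex-4-ene-1,2-diol 1,2-acetonide | CCCCCCCC/C=C\CCCCCCCCCCC[C@]1(OC(C)(C)O2)C(OC)(OC)C=C[C@H](O[Si](C)(C)C(C)(C)C)[C@H]12 | intermediate
20 | (4S,5R,6R)-4,5,6-trihydroxy-6-[(12Z)-henicos-12-en-1-yl]cyclohex-2-en-1-one | CCCCCCCC/C=C\CCCCCCCCCCC[C@]1(O)C(=O)C=C[C@H](O)[C@H]1O | target

**Step count and risks**

Total step count: 12. Longest linear sequence: 11 steps (steps 1–9, 11, 12); step 10 is the one-step side branch.

Steps most likely to fail:

Step 11. Borate formation may be incomplete, residual t-BuLi may attack boron, or part of the β-iodo boronic ester may leave by a syn pathway and erode the Z purity. The fallback sets out from chloride 11 and comes back at 19. Finkelstein exchange (NaI, acetone, reflux) should give the primary iodide F1. Dec-1-yne 13 is deprotonated (n-BuLi, THF, −78 → 0 °C) to lithium dec-1-ynide F2, which is alkylated by F1 in THF/DMPU to the internal alkyne F3; this forms the same C11'–C12' bond as an sp3–sp bond. Lindlar semi-hydrogenation (H2, Pd/CaCO3 poisoned with Pb(OAc)2, quinoline, EtOAc) should then add hydrogen syn to give the Z alkene 19, the ring alkene being left alone.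

Step 4. The catalyst may discriminate poorly between the two vinylic flanks of the cross-conjugated dienone, or the dienol may aromatise during work-up. The fallback sets out from dienone 6 and comes back at 7. Luche reduction (NaBH4, CeCl3·7H2O, MeOH, −78 °C) gives the racemic dienol F4. Kinetic resolution with Burkholderia cepacia lipase and vinyl acetate in MTBE is expected, by the usual empirical rule for secondary alcohols with the C–Br flank as the large group, to acylate the (R)-enantiomer to the (R)-acetate F5, which is separated from the unreacted (S)-alcohol. Methanolysis (K2CO3, MeOH, 0 °C) of F5 returns 7.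

Step 9. Activation of the primary C–Cl bond by the boryl copper species may be sluggish, and the strong alkoxide base may cause loss of material on long reaction times. The fallback sets out from chloride 11 and comes back at 12. Magnesium insertion (Mg turnings activated with 1,2-dibromoethane, THF, reflux) should give the alkylmagnesium chloride F6, which is quenched at −78 °C with 2-isopropoxy-4,4,5,5-tetramethyl-1,3,2-dioxaborolane to give 12; ketals, silyl ether and the ring alkene tolerate the Grignard reagent.

Further compounds
F1 | step 11 | iodide corresponding to 11 (Cl replaced by I) | ICCCCCCCCCCC[C@]1(OC(C)(C)O2)C(OC)(OC)C=C[C@H](O[Si](C)(C)C(C)(C)C)[C@H]12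
F2 | step 11 | lithium dec-1-ynide | [Li]C#CCCCCCCCC
F3 | step 11 | (1R,2R,3S)-3-(tert-butyldimethylsilyloxy)-1-(henicos-12-yn-1-yl)-6,6-dimethoxycyclohex-4-ene-1,2-diol 1,2-acetonide | CCCCCCCCC#CCCCCCCCCCCC[C@]1(OC(C)(C)O2)C(OC)(OC)C=C[C@H](O[Si](C)(C)C(C)(C)C)[C@H]12
F4 | step 4 | racemic 2-bromo-5-(11-chloroundecyl)-4,4-dimethoxycyclohexa-2,5-dien-1-ol | ClCCCCCCCCCCCC1=CC(O)C(Br)=CC1(OC)OC
F5 | step 4 | (1R)-2-bromo-5-(11-chloroundecyl)-4,4-dimethoxycyclohexa-2,5-dien-1-yl acetate | ClCCCCCCCCCCCC1=C[C@@H](OC(C)=O)C(Br)=CC1(OC)OC
F6 | step 9 | alkylmagnesium chloride corresponding to 11 (C–Cl replaced by C–MgCl) | Cl[Mg]CCCCCCCCCCC[C@]1(OC(C)(C)O2)C(OC)(OC)C=C[C@H](O[Si](C)(C)C(C)(C)C)[C@H]12
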